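**Retrosynthetic overview**
1. Target ⇒ (retro-[4+2], bonds C2–C2′ and C5–C1′) myrcene + 1-oxoeudesma-2,4-dien-12,6-olide ⇒ (retro-6π, bond C1–C10) Z-dienylketene ⇒ (retro-4π, bond C1–C4) 4-methyl-4-(cyclohexenyl)cyclobut-2-enone. In the forward direction one heating turns the four-membered ring C1–C2–C3–C4 into six-membered ring A by taking in C5 and C10, and bridges it with myrcene.
2. Enabling feature: ring A, C1(=O)–C2H–C3H=C4(CH3)–C5–C10(CH3), is a cyclohex-3-enone bridged from C2 to C5 by C2′–C1′ (a bicyclo[2.2.2]oct-5-en-2-one). Its C3=C4 bond is the Diels–Alder retron of a 2,4-dienone, the fully substituted C10 next to C1=O keeps that dienone from aromatising, and C1–C4 with the C4 methyl group are the four carbons of a cyclobutenone attached to the C5=C10 alkene of ring B.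
3. Cyclobutenone ⇐ cyclobutanone (selenoxide elimination) ⇐ C4 methyl ketone (sulfonium cyclopropylide spiroannulation) ⇐ C5 vinyl triflate (Stille coupling).
4. Vinyl triflate lactone ⇐ (R)-carvone. C7 comes from the chiral pool, C6 from a Rubottom oxidation anti to the isopropenyl group, C5=C10 from conjugate reduction and enolate triflation, and C11/C12 from hydroboration, oxidative lactonisation and equilibration.
5. Ring order: ring B (from carvone) → γ-lactone → four-membered ring → ring A (four to six atoms) → bridge ring of the bicyclo[2.2.2]octenone.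

Key step: step 11

Numbering used below (eudesmane and myrcene): C1 ketone carbon, C2 bridgehead CH, C3=C4, C5 quaternary bridgehead, C6 (O-bearing), C7, C8, C9, C10 (quaternary), C11, C12 (lactone C=O), C13 (CH3 on C11), C14 (CH3 on C10), C15 (CH3 on C4). C1′ (CH2) and C2′ (CH) are the former vinyl carbons of myrcene. β is the face that carries C14.
Remark on the chemistry: centres that form as mixtures and are later equilibrated or erased are left open in the SMILES. These are C11 before step 7 and the ring carbons of the four-membered ring. All other centres are drawn.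

**Step 1**
Reactants: 1 (R)-(−)-carvone
Product: 2 tert-butyl(dimethyl){[(3R)-6-methyl-3-(prop-1-en-2-yl)cyclohexa-1,5-dien-1-yl]oxy}silane
Conditions: TBSOTf, Et3N, CH2Cl2, 0 °C
Reagents that add atoms: tert-butyldimethylsilyl triflate, CC(C)(C)[Si](C)(C)OS(=O)(=O)C(F)(F)F
Why: Soft enolisation with silyl triflate and amine removes an α′ proton at C6 and gives the cross-conjugated 2-silyloxydiene without touching C7.

**Step 2**
Reactants: 2 silyl dienol ether
Product: 4 (5S,6S)-6-(tert-butyldimethylsilyloxy)-2-methyl-5-(prop-1-en-2-yl)cyclohex-2-en-1-one, via siloxy epoxide 3 (not isolated)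
Conditions: mCPBA, hexane–CH2Cl2, −20 to 0 °C
Reagents that add atoms: mCPBA, OOC(=O)c1cccc(Cl)c1
Why: In this Rubottom oxidation the peracid attacks the most electron-rich C5=C6 enol ether bond anti to the C7 isopropenyl group, and epoxide opening with 1,4-silyl shift sets C6 trans to C7, which is also the diequatorial, thermodynamically preferred arrangement.

**Step 3**
Reactants: 4 α-silyloxy enone
Product: 6 (5S,6S)-6-(tert-butyldimethylsilyloxy)-2-methyl-5-(prop-1-en-2-yl)cyclohex-1-en-1-yl trifluoromethanesulfonate, via lithium enolate 5 (not isolated)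
Conditions: LiBH(s-Bu)3, THF, −78 °C; then PhNTf2, −78 °C to rt
Reagents that add atoms: N-phenylbis(trifluoromethanesulfonimide), FC(F)(F)S(=O)(=O)N(c1ccccc1)S(=O)(=O)C(F)(F)F
Why: Conjugate hydride addition by the bulky borohydride gives the C5=C10 enolate regiospecifically, and O-sulfonylation of that enolate fixes the tetrasubstituted double bond as a vinyl triflate.

**Step 4**
Reactants: 6 vinyl triflate
Product: 8 (5S,6S)-6-(tert-butyldimethylsilyloxy)-5-(1-hydroxypropan-2-yl)-2-methylcyclohex-1-en-1-yl trifluoromethanesulfonate (C11 epimers), via B-alkyl-9-BBN adduct 7 (not isolated)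
Conditions: 9-BBN, THF, 0 °C to rt; then H2O2, aq NaOAc, 0 °C
Reagents that add atoms: hydrogen peroxide, OO
Why: In this hydroboration–oxidation 9-BBN reacts only with the 1,1-disubstituted isopropenyl group (the other alkene is tetrasubstituted and electron-poor) and places boron on the terminal carbon, while the C11 centre it creates is corrected in step 7.

**Step 5**
Reactants: 8 silyl ether alcohol
Product: 9 (5S,6S)-6-hydroxy-5-(1-hydroxypropan-2-yl)-2-methylcyclohex-1-en-1-yl trifluoromethanesulfonate (C11 epimers)
Conditions: aq HF, MeCN, 0 °C to rt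
Reagents that add atoms: none
Why: Acidic fluoride cleaves the silyl ether through the strong Si–F bond and leaves the vinyl triflate intact, whereas basic fluoride could attack its sulfur.

**Step 6**
Reactants: 9 diol
Product: 11 (3aS,7aS)-3,6-dimethyl-2-oxo-2,3,3a,4,5,7a-hexahydro-1-benzofuran-7-yl trifluoromethanesulfonate (C11 epimers), via lactol 10 (not isolated)
Conditions: TEMPO (cat.), PhI(OAc)2, CH2Cl2, rt
Reagents that add atoms: none
Why: The oxoammonium oxidation takes the primary alcohol first, the hydroxy aldehyde closes to the lactol and is oxidised on to the γ-lactone, and since C6 and C7 are untouched the ring fusion is trans.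

**Step 7**
Reactants: 11 lactone epimers
Product: 12 (3S,3aS,7aS)-3,6-dimethyl-2-oxo-2,3,3a,4,5,7a-hexahydro-1-benzofuran-7-yl trifluoromethanesulfonate
Conditions: DBU, toluene, 90 °C
Reagents that add atoms: none
Why: Base-mediated epimerisation through the lactone enolate places C13 under thermodynamic control on the side of H-7 and anti to C8 (11S), the stable arrangement of trans-fused 12,6-olides.

**Step 8**
Reactants: 12 (11S)-lactone triflate
Product: 14 (3S,3aS,7aS)-7-acetyl-3,6-dimethyl-3a,4,5,7a-tetrahydro-1-benzofuran-2(3H)-one, via ethyl enol ether 13 (not isolated)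
Conditions: Bu3SnC(OEt)=CH2, Pd(PPh3)4 (cat.), LiCl, THF, 65 °C; then 1 M HCl, THF, rt
Reagents that add atoms: tributyl(1-ethoxyvinyl)stannane, CCCC[Sn](CCCC)(CCCC)C(=C)OCC; water, O
Why: In this Stille coupling the vinyl triflate adds oxidatively to zerovalent palladium, the small α-ethoxyvinyl group is transferred as an acetyl anion equivalent even to the hindered C5, and mild acid hydrolyses the enol ether to the C4 methyl ketone.

**Step 9**
Reactants: 14 acetyl lactone
Product: 16 (3S,3aS,7aS)-3,6-dimethyl-7-(1-methyl-2-oxocyclobutyl)-3a,4,5,7a-tetrahydro-1-benzofuran-2(3H)-one (either C4 configuration), via oxaspiropentane 15 (not isolated)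
Conditions: cyclopropyldiphenylsulfonium tetrafluoroborate, KN(SiMe3)2, DME, −45 °C; then 14, to 0 °C; then LiBF4 (cat.), toluene, rt
Reagents that add atoms: cyclopropyldiphenylsulfonium tetrafluoroborate, C1CC1[S+](c1ccccc1)c1ccccc1.F[B-](F)(F)F
Why: In this cyclobutanone spiroannulation (sulfur ylide epoxidation followed by oxaspiropentane-to-cyclobutanone rearrangement) the unstabilised ylide adds 1,2 to the twisted methyl ketone, and lithium-assisted ionisation at the tertiary allylic C4 triggers the cyclopropane bond shift, the C4 configuration being irrelevant because it is erased in step 11.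

**Step 10**
Reactants: 16 cyclobutanone
Product: 19 (3S,3aS,7aS)-3,6-dimethyl-7-(1-methyl-4-oxocyclobut-2-en-1-yl)-3a,4,5,7a-tetrahydro-1-benzofuran-2(3H)-one (either C4 configuration), via α-phenylselenide 17 (not isolated), via selenoxide 18 (not isolated)
Conditions: LiN(SiMe3)2, THF, −78 °C; PhSeCl; then mCPBA, CH2Cl2, −78 °C; i-Pr2NH, to 0 °C
Reagents that add atoms: none
Why: Kinetic enolisation occurs at C2, the only enolisable ketone position and more acidic than the lactone C11–H, and selenenylation, cold oxidation and selenoxide syn-elimination introduce C2=C3 at or below 0 °C, well under the ring-opening temperature of the product.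

**Step 11**
Reactants: 19 4-methyl-4-alkenylcyclobutenone; 20 myrcene (7-methyl-3-methylideneocta-1,6-diene)
Product: 23 target CNP0385704.1, via Z-dienylketene 21 (not isolated), via dienone 22 (not isolated)
Conditions: 20 (15 equiv), BHT (cat.), toluene (0.02 M in 19), sealed tube, 110 °C
Reagents that add atoms: none
Why: Heat opens the cyclobutenone by conrotatory 4π cleavage of C1–C4; the E dienylketene can only reclose, so the material drains through Z ketene 21, whose 6π electrocyclisation bonds C1 to C10, inserts C5 and C10 of ring B into the former four-membered ring (four to six atoms) and gives dienone 22, which the excess myrcene intercepts in a [4+2] cycloaddition. The closest known reactions are the thermal ring expansion of 4-alkenylcyclobutenones (Moore rearrangement, second half of the Danheiser benzannulation), here halted at the cyclohexa-2,4-dienone because C10 is fully substituted, and the Diels–Alder reactions of 6,6-disubstituted cyclohexa-2,4-dienones with alkenes. Ring A closes by disrotatory 6π electrocyclisation (C1–C10), and the bridge ring C2–C2′–C1′–C5–C4–C3 of the bicyclo[2.2.2]octenone closes by a suprafacial intermolecular [4+2] that forms C2–C2′ and C5–C1′. C10 is controlled by the trans-fused lactone: with O6 and C11 locked equatorial, only bonding of C1 to the α face of C10 lets C14 turn axial (β) while ring B relaxes from half-chair to chair, the other mode forcing a twist-boat. C5 and C2 follow from addition to the β face of 22, because at C10 the methyl group (β) is the smaller of the two out-of-plane groups, at C6 the β side carries only H, and the chair of ring B lies on the α side with axial H-7 and H-9 pointing at the α lobe of C5, while C2′ follows from the endo rule with the remaining diene unit of myrcene lying under C3=C4. The selectivities needed are secured as follows: the intramolecular 6π closure outruns any trapping of the ketene, the monosubstituted vinyl group is the least hindered 2π unit of myrcene, its CH2 terminus (larger HOMO coefficient) bonds to C5 (the δ-carbon with the largest LUMO coefficient of the dienone), and excess myrcene at high dilution of 19 suppresses dimerisation of 22.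

**Compound list**
1 | (R)-(−)-carvone | CC1=CC[C@H](CC1=O)C(C)=C | starting material
2 | carvone TBS dienol ether, (3R) | CC1=CC[C@H](C=C1O[Si](C)(C)C(C)(C)C)C(C)=C | intermediate
3 | siloxy epoxide (epoxide anti to isopropenyl) | CC1=CC[C@@H](C(C)=C)[C@@H]2O[C@]12O[Si](C)(C)C(C)(C)C | intermediate
4 | (5S,6S)-6-(TBS-oxy)carvone | CC1=CC[C@@H](C(C)=C)[C@H](O[Si](C)(C)C(C)(C)C)C1=O | intermediate
5 | lithium C5=C10 enolate | [Li+].CC1=C([O-])[C@@H](O[Si](C)(C)C(C)(C)C)[C@H](C(C)=C)CC1 | intermediate
6 | (5S,6S)-vinyl triflate | CC1=C(OS(=O)(=O)C(F)(F)F)[C@@H](O[Si](C)(C)C(C)(C)C)[C@H](C(C)=C)CC1 | intermediate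
7 | B-alkyl-9-BBN adduct (C11 open) | CC1=C(OS(=O)(=O)C(F)(F)F)[C@@H](O[Si](C)(C)C(C)(C)C)[C@H](C(C)CB2C3CCCC2CCC3)CC1 | intermediate
8 | primary alcohol (C11 open) | CC1=C(OS(=O)(=O)C(F)(F)F)[C@@H](O[Si](C)(C)C(C)(C)C)[C@H](C(C)CO)CC1 | intermediate
9 | diol (C11 open) | CC1=C(OS(=O)(=O)C(F)(F)F)[C@@H](O)[C@H](C(C)CO)CC1 | intermediate
10 | lactol (C11 and C12 open) | CC1C(O)O[C@@H]2C(OS(=O)(=O)C(F)(F)F)=C(C)CC[C@@H]12 | intermediate
11 | trans-lactone triflate (C11 open) | CC1C(=O)O[C@@H]2C(OS(=O)(=O)C(F)(F)F)=C(C)CC[C@@H]12 | intermediate
12 | (3S,3aS,7aS)-lactone triflate | C[C@@H]1C(=O)O[C@@H]2C(OS(=O)(=O)C(F)(F)F)=C(C)CC[C@@H]12 | intermediate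
13 | 7-(1-ethoxyvinyl) lactone | C[C@@H]1C(=O)O[C@@H]2C(C(=C)OCC)=C(C)CC[C@@H]12 | intermediate
14 | (3S,3aS,7aS)-7-acetyl lactone | C[C@@H]1C(=O)O[C@@H]2C(C(C)=O)=C(C)CC[C@@H]12 | intermediate
15 | oxaspiropentane (C4 open) | C[C@@H]1C(=O)O[C@@H]2C(C3(C)OC34CC4)=C(C)CC[C@@H]12 | intermediate
16 | 2-methyl-2-alkenylcyclobutanone (C4 open) | C[C@@H]1C(=O)O[C@@H]2C(C3(C)CCC3=O)=C(C)CC[C@@H]12 | intermediate
17 | α-phenylselenide (C2 and C4 open) | C[C@@H]1C(=O)O[C@@H]2C(C3(C)CC([Se]c4ccccc4)C3=O)=C(C)CC[C@@H]12 | intermediate
18 | selenoxide (C2, C4 and Se open) | C[C@@H]1C(=O)O[C@@H]2C(C3(C)CC([Se](=O)c4ccccc4)C3=O)=C(C)CC[C@@H]12 | intermediate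
19 | 4-methyl-4-alkenylcyclobutenone (C4 open) | C[C@@H]1C(=O)O[C@@H]2C(C3(C)C=CC3=O)=C(C)CC[C@@H]12 | intermediate
20 | myrcene | C=CC(=C)CCC=C(C)C | starting material
21 | (3Z)-dienylketene | O=C=C/C=C(/C)C1=C(C)CC[C@@H]2[C@@H]1OC(=O)[C@H]2C | intermediate
22 | (11S)-1-oxoeudesma-2,4-dien-12,6α-olide (10β-methyl) | C[C@@H]1C(=O)O[C@@H]2C3=C(C)C=CC(=O)[C@]3(C)CC[C@@H]12 | intermediate
23 | CNP0385704.1 | C=C(CCC=C(C)C)[C@H]1C[C@@]23C(C)=C[C@@H]1C(=O)[C@]2(C)CC[C@H]1[C@H](C)C(=O)O[C@@H]13 | target

**Total step count:** 11. **Longest linear sequence:** 11 steps from (R)-carvone.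

**Steps most likely to fail**

1. Step 11. The bimolecular cycloaddition may not keep pace with the formation of dienone 22.
   - This opens the way to dimerisation of 22, to reaction of myrcene through its diene unit at C2=C3, to polymerisation of myrcene, and to a 1,5-hydrogen shift in the E ketene.
   - Facial selectivity at C5 may also be low, and long heating may start a Cope rearrangement of the endo-alkenyl adduct.
   - Fallback (sets out from 19, returns at 23): the hydrocarbon is replaced by an enone that has no diene unit and is a faster 2π partner, and the methylidene group is installed afterwards. 4-Methylpent-3-enylmagnesium bromide is added to acrolein to give 7-methylocta-1,6-dien-3-ol F1, which MnO2 oxidises to 7-methylocta-1,6-dien-3-one F2. Heating 19 with a small excess of F2 in toluene runs the same ring expansion through 21 and 22 and should give the endo side-chain ketone adduct F3 with the same regiochemistry. The less hindered side-chain ketone is then methylenated with Zn, CH2Br2 and TiCl4. This reagent is non-basic, so C2′ is not epimerised. The C1 ketone is shielded by C10 and the bridgehead, and the lactone is inert, so 23 should result.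

2. Step 10. The strained ketone may undergo Baeyer–Villiger attack during the oxidation, selenium by-products may add back to the strained enone, or the ring may open prematurely during the elimination.
   - Fallback (sets out from 16, returns at 19): a Saegusa–Ito oxidation replaces the chalcogen chemistry. TMSOTf and Et3N convert 16 into the 1-(trimethylsilyloxy)cyclobutene F4. Pd(OAc)2 in MeCN at room temperature forms the divalent palladium enolate, whose β-hydride elimination gives 19 without any peroxide or nucleophilic by-product.

3. Step 9. The basic ylide may deprotonate 14 at C14 or C9. The extended enolate can then expel the lactone carboxylate from C6, and attack at the lactone carbonyl is also possible.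
   - Fallback (sets out from 14, returns at 16): a non-basic organocerium reagent is used instead. Cyclopropyl phenyl sulfide is lithiated with n-BuLi and transmetallated with CeCl3. Addition to the ketone of 14 at −78 °C gives the 1-(phenylthio)cyclopropyl carbinol F5. TsOH in wet toluene ionises the tertiary allylic alcohol, the cyclopropane bond migrates, and hydrolysis of the thionium ion gives 16.

**Further compounds**
F1 | step 11 | 7-methylocta-1,6-dien-3-ol | C=CC(O)CCC=C(C)C
F2 | step 11 | 7-methylocta-1,6-dien-3-one | C=CC(=O)CCC=C(C)C
F3 | step 11 | endo side-chain ketone adduct | CC(C)=CCCC(=O)[C@H]1C[C@@]23C(C)=C[C@@H]1C(=O)[C@]2(C)CC[C@H]1[C@H](C)C(=O)O[C@@H]13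
F4 | step 10 | 1-(trimethylsilyloxy)cyclobutene | C[C@@H]1C(=O)O[C@@H]2C(C3(C)CC=C3O[Si](C)(C)C)=C(C)CC[C@@H]12
F5 | step 9 | 1-(phenylthio)cyclopropyl carbinol | C[C@@H]1C(=O)O[C@@H]2C(C(C)(O)C3(Sc4ccccc4)CC3)=C(C)CC[C@@H]12
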